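**Retrosynthetic overview**
1. Lespedezaflavanone C (21) ⇐ removal of three MOM ethers from the protected flavanonol 20.
2. Ring C of 20 ⇐ ring contraction of the seven-membered cyclic acetal 18 (a 2-aryl-4H-1,3-benzodioxepin-5-one): the acetal carbon shifts 1,2 from oxygen to the neighbouring enolisable carbon, forming C2–C3 and both stereocentres.
3. 18 ⇐ acetalisation of the ring A hydroxymethyl ketone 10 with the ring B aldehyde 16. Rings A and B come from the starting arenes; the seven-membered acetal ring is formed first and then contracted to ring C.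
4. 10 ⇐ resorcinol (MOM protection, C–H borylation/oxidation, ortho-prenylation, ortho-formylation, hydroxymethylation); 16 ⇐ 4-bromophenol (ortho-prenylation, MOM protection, Br–Li exchange/DMF).

Assumption: the sense of induction in step 10 cannot be predicted with certainty; the route is written with the ligand enantiomer that delivers the (2R,3R) product, a choice fixed by the first run.

**Step 1**
Reactants: 1 resorcinol
Product: 2 1,3-bis(methoxymethoxy)benzene
Conditions: NaH (2.4 equiv), MOMCl (2.4 equiv), DMF, 0 °C → rt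
Reagents that add atoms: chloromethyl methyl ether, COCCl
Why: Williamson-type O-alkylation of the bis-phenoxide (MOM protection) is high-yielding on resorcinol and creates no stereocentre.

**Step 2**
Reactants: 2 1,3-bis(methoxymethoxy)benzene
Product: 4 3,5-bis(methoxymethoxy)phenol, via arylboronate 3 (not isolated)
Conditions: [Ir(OMe)(cod)]2 (1.5 mol %), dtbpy (3 mol %), B2pin2 (1.0 equiv), cyclohexane, 80 °C; then 30 % H2O2, aq NaOH, THF, 0 °C
Reagents that add atoms: bis(pinacolato)diboron, CC1(C)OB(OC1(C)C)B1OC(C)(C)C(C)(C)O1 (boron carried by 3 only); hydrogen peroxide, OO (phenol oxygen of 4)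
Why: Sterically controlled iridium-catalysed C–H borylation takes the only position not ortho to a substituent (C5), and basic peroxide oxidation of the C–B bond, which MOM ethers tolerate, gives the phenol with exactly one free hydroxyl.

**Step 3**
Reactants: 4 3,5-bis(methoxymethoxy)phenol; 5 prenyl bromide (1-bromo-3-methylbut-2-ene)
Product: 6 3,5-bis(methoxymethoxy)-2-(3-methylbut-2-en-1-yl)phenol
Conditions: NaH (1.05 equiv), toluene, 0 °C; then 5 (1.0 equiv), rt
Reagents that add atoms: none
Why: Ortho-C-alkylation of the sodium phenoxide as a tight ion pair in a non-polar solvent (phenoxide C-prenylation) uses two equivalent ortho positions, so one ortho isomer forms; the O-prenyl ether and the 4-prenyl isomer are expected as separable by-products, so the yield will be moderate.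

**Step 4**
Reactants: 6 3,5-bis(methoxymethoxy)-2-(3-methylbut-2-en-1-yl)phenol; 7 formaldehyde (used as paraformaldehyde)
Product: 9 2-hydroxy-4,6-bis(methoxymethoxy)-3-(3-methylbut-2-en-1-yl)benzaldehyde, via benzylic alcohol 8 (not isolated)
Conditions: MgCl2 (2 equiv), Et3N (4 equiv), paraformaldehyde (6 equiv), MeCN, 80 °C
Reagents that add atoms: none
Why: In the magnesium-mediated ortho-formylation of phenols (Casnati–Skattebøl) the magnesium phenoxide delivers formaldehyde only to the single free ortho position, and a second formaldehyde oxidises the benzylic alkoxide by hydride transfer; the conditions are non-acidic, so MOM and prenyl groups survive.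

**Step 5**
Reactants: 9 2-hydroxy-4,6-bis(methoxymethoxy)-3-(3-methylbut-2-en-1-yl)benzaldehyde; 7 formaldehyde (used as paraformaldehyde)
Product: 10 2-hydroxy-1-[2-hydroxy-4,6-bis(methoxymethoxy)-3-(3-methylbut-2-en-1-yl)phenyl]ethan-1-one
Conditions: paraformaldehyde (3 equiv), 3-ethylbenzothiazolium bromide (15 mol %), i-Pr2NEt (15 mol %), THF, 60 °C
Reagents that add atoms: none
Why: In this thiazolium-carbene-catalysed crossed acyloin reaction (hydroxymethylation of an aldehyde) the Breslow intermediate of the aryl aldehyde adds to the far more electrophilic formaldehyde, giving the hydroxymethyl ketone without touching alkenes or acetals.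

**Step 6**
Reactants: 11 4-bromophenol; 5 prenyl bromide (1-bromo-3-methylbut-2-ene)
Product: 12 4-bromo-2-(3-methylbut-2-en-1-yl)phenol
Conditions: NaH (1.05 equiv), toluene, 0 °C; then 5 (1.0 equiv), rt
Reagents that add atoms: none
Why: Ortho-C-prenylation of the sodium phenoxide in a non-polar solvent works here because the para position is blocked by bromine, so only ortho-C- and O-alkylation compete.

**Step 7**
Reactants: 12 4-bromo-2-(3-methylbut-2-en-1-yl)phenol
Product: 13 4-bromo-1-(methoxymethoxy)-2-(3-methylbut-2-en-1-yl)benzene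
Conditions: NaH (1.2 equiv), MOMCl (1.2 equiv), THF, 0 °C → rt
Reagents that add atoms: chloromethyl methyl ether, COCCl
Why: MOM protection by Williamson-type O-alkylation masks the phenol for the organolithium step and matches the ring A protecting groups for a single final deprotection.

**Step 8**
Reactants: 13 4-bromo-1-(methoxymethoxy)-2-(3-methylbut-2-en-1-yl)benzene; 14 N,N-dimethylformamide
Product: 16 4-(methoxymethoxy)-3-(3-methylbut-2-en-1-yl)benzaldehyde, via aryllithium 15 (not isolated)
Conditions: n-BuLi (1.05 equiv), THF, −78 °C; then DMF (1.5 equiv), −78 °C → 0 °C; aq work-up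
Reagents that add atoms: n-butyllithium, [Li]CCCC (lithium carried by 15 only)
Why: Bromine–lithium exchange outruns any deprotonation at −78 °C and the aryllithium is formylated by DMF (Bouveault aldehyde synthesis), with the MOM ether and prenyl group inert.

**Step 9**
Reactants: 16 4-(methoxymethoxy)-3-(3-methylbut-2-en-1-yl)benzaldehyde; 10 2-hydroxy-1-[2-hydroxy-4,6-bis(methoxymethoxy)-3-(3-methylbut-2-en-1-yl)phenyl]ethan-1-one
Product: 18 racemic 6,8-bis(methoxymethoxy)-2-[4-(methoxymethoxy)-3-(3-methylbut-2-en-1-yl)phenyl]-9-(3-methylbut-2-en-1-yl)-4H-1,3-benzodioxepin-5-one, via dimethyl acetal 17 (not isolated)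
Conditions: 16, HC(OMe)3, PPTS (5 mol %), MeOH, rt; evaporate; then 10, PPTS (5 mol %), toluene, 5 Å MS, 40 °C; filter through basic alumina
Reagents that add atoms: trimethyl orthoformate, COC(OC)OC (methoxy groups carried by 17 only)
Why: In this acid-catalysed acetal exchange (transacetalisation) the primary hydroxyl of 10 exchanges first and the chelated phenol then closes the seven-membered ring as methanol is removed; the acetal centre forms racemic, which does not matter because it is planarised in step 10.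

**Step 10**
Reactants: 18 racemic 6,8-bis(methoxymethoxy)-2-[4-(methoxymethoxy)-3-(3-methylbut-2-en-1-yl)phenyl]-9-(3-methylbut-2-en-1-yl)-4H-1,3-benzodioxepin-5-one
Product: 20 (2R,3R)-3-hydroxy-5,7-bis(methoxymethoxy)-2-[4-(methoxymethoxy)-3-(3-methylbut-2-en-1-yl)phenyl]-8-(3-methylbut-2-en-1-yl)-2,3-dihydro-4H-chromen-4-one, via ring-opened ion pair 19 (not isolated)
Conditions: Cu(OTf)2 (10 mol %), t-Bu-box [2,2'-(propane-2,2-diyl)bis(4-tert-butyl-4,5-dihydrooxazole)] (11 mol %, whichever enantiomer gives (2R,3R)-20), 2,6-lutidine (20 mol %), 4 Å MS, CH2Cl2, −20 °C → rt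
Reagents that add atoms: none
Why: Proposed new method: the divalent-copper bis(oxazoline) Lewis acid chelates the C5 carbonyl and the acetal oxygen O3 of 18, 2,6-lutidine soft-enolises the chelate at C4, and heterolysis of the activated C2–O3 bond gives a copper enediolate tethered to an aryloxy-stabilised 4-alkoxybenzyl cation (ion pair 19) that collapses by 6-endo C–C bond formation (the 5-endo closure at the other enediolate carbon is disfavoured), so the acetal carbon shifts 1,2 from oxygen to carbon and the seven-membered ring contracts to ring C; because C2 of racemic 18 is planar in 19 the process is enantioconvergent, the ligand shields one face of the enediolate to set C3, and chair-like closure with the aryl group equatorial sets C2 trans to it, giving (2R,3R); the closest known reaction types are the [1,2]-Wittig rearrangement of acetals and of α-alkoxy ketone enolates, the Petasis–Ferrier rearrangement, and additions of chiral metal enolates formed by soft enolisation to oxocarbenium ions.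

**Step 11**
Reactants: 20 (2R,3R)-3-hydroxy-5,7-bis(methoxymethoxy)-2-[4-(methoxymethoxy)-3-(3-methylbut-2-en-1-yl)phenyl]-8-(3-methylbut-2-en-1-yl)-2,3-dihydro-4H-chromen-4-one
Product: 21 lespedezaflavanone C, (2R,3R)-3,5,7-trihydroxy-2-[4-hydroxy-3-(3-methylbut-2-en-1-yl)phenyl]-8-(3-methylbut-2-en-1-yl)-2,3-dihydro-4H-chromen-4-one
Conditions: 3 M aq HCl/MeOH (1:10), 40 °C, monitored and stopped at full conversion
Reagents that add atoms: none
Why: Mild acidic methanolysis cleaves the three MOM acetals; the conditions are chosen to leave the prenyl groups uncyclised and the trans-diequatorial C2/C3 stereocentres unepimerised.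

**Compound list**
1 | resorcinol | Oc1cccc(O)c1 | starting material
2 | 1,3-bis(methoxymethoxy)benzene | COCOc1cccc(OCOC)c1 | intermediate
3 | 2-[3,5-bis(methoxymethoxy)phenyl]-4,4,5,5-tetramethyl-1,3,2-dioxaborolane | COCOc1cc(OCOC)cc(c1)B1OC(C)(C)C(C)(C)O1 | intermediate
4 | 3,5-bis(methoxymethoxy)phenol | COCOc1cc(O)cc(OCOC)c1 | intermediate
5 | prenyl bromide (1-bromo-3-methylbut-2-ene) | CC(C)=CCBr | starting material
6 | 3,5-bis(methoxymethoxy)-2-(3-methylbut-2-en-1-yl)phenol | CC(C)=CCc1c(O)cc(OCOC)cc1OCOC | intermediate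
7 | formaldehyde (used as paraformaldehyde) | C=O | starting material
8 | 2-(hydroxymethyl)-3,5-bis(methoxymethoxy)-6-(3-methylbut-2-en-1-yl)phenol (magnesium phenoxide in the flask) | OCc1c(O)c(CC=C(C)C)c(OCOC)cc1OCOC | intermediate
9 | 2-hydroxy-4,6-bis(methoxymethoxy)-3-(3-methylbut-2-en-1-yl)benzaldehyde | O=Cc1c(O)c(CC=C(C)C)c(OCOC)cc1OCOC | intermediate
10 | 2-hydroxy-1-[2-hydroxy-4,6-bis(methoxymethoxy)-3-(3-methylbut-2-en-1-yl)phenyl]ethan-1-one | O=C(CO)c1c(O)c(CC=C(C)C)c(OCOC)cc1OCOC | intermediate
11 | 4-bromophenol | Oc1ccc(Br)cc1 | starting material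
12 | 4-bromo-2-(3-methylbut-2-en-1-yl)phenol | CC(C)=CCc1cc(Br)ccc1O | intermediate
13 | 4-bromo-1-(methoxymethoxy)-2-(3-methylbut-2-en-1-yl)benzene | CC(C)=CCc1cc(Br)ccc1OCOC | intermediate
14 | N,N-dimethylformamide | CN(C)C=O | starting material
15 | [4-(methoxymethoxy)-3-(3-methylbut-2-en-1-yl)phenyl]lithium | [Li]c1ccc(OCOC)c(CC=C(C)C)c1 | intermediate
16 | 4-(methoxymethoxy)-3-(3-methylbut-2-en-1-yl)benzaldehyde | O=Cc1ccc(OCOC)c(CC=C(C)C)c1 | intermediate
17 | 4-(dimethoxymethyl)-1-(methoxymethoxy)-2-(3-methylbut-2-en-1-yl)benzene | COC(OC)c1ccc(OCOC)c(CC=C(C)C)c1 | intermediate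
18 | racemic 6,8-bis(methoxymethoxy)-2-[4-(methoxymethoxy)-3-(3-methylbut-2-en-1-yl)phenyl]-9-(3-methylbut-2-en-1-yl)-4H-1,3-benzodioxepin-5-one | O=C1COC(c2ccc(OCOC)c(CC=C(C)C)c2)Oc2c(CC=C(C)C)c(OCOC)cc(OCOC)c21 | intermediate
19 | ring-opened ion pair: enediolate tethered to the aryloxy-stabilised benzylic cation (copper-bound in the flask, drawn without the metal) | [O-]C=C(O)c1c(OCOC)cc(OCOC)c(CC=C(C)C)c1[O+]=Cc1ccc(OCOC)c(CC=C(C)C)c1 | intermediate
20 | (2R,3R)-3-hydroxy-5,7-bis(methoxymethoxy)-2-[4-(methoxymethoxy)-3-(3-methylbut-2-en-1-yl)phenyl]-8-(3-methylbut-2-en-1-yl)-2,3-dihydro-4H-chromen-4-one | CC(C)=CCc1cc([C@H]2Oc3c(CC=C(C)C)c(OCOC)cc(OCOC)c3C(=O)[C@@H]2O)ccc1OCOC | intermediate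
21 | lespedezaflavanone C, (2R,3R)-3,5,7-trihydroxy-2-[4-hydroxy-3-(3-methylbut-2-en-1-yl)phenyl]-8-(3-methylbut-2-en-1-yl)-2,3-dihydro-4H-chromen-4-one | CC(C)=CCc1cc([C@H]2Oc3c(CC=C(C)C)c(O)cc(O)c3C(=O)[C@@H]2O)ccc1O | target

**Step count and risks**
Total steps: 11. Longest linear sequence: 8 steps (steps 1–5, 9, 10, 11); the ring B branch (steps 6–8) joins at step 9.

Step 10 (the proposed ring contraction) is the most likely to fail. The cation in 19 may be trapped by the neighbouring prenyl alkene in a Prins-type closure, ionisation may occur mainly at the aryl oxygen without product formation, or the enantioselectivity may be low. The fallback uses known chalcone-epoxide chemistry and sets out from aldehyde 9. MeMgBr (excess, THF, 0 °C) gives racemic 2-(1-hydroxyethyl)-3,5-bis(methoxymethoxy)-6-(3-methylbut-2-en-1-yl)phenol F1, and MnO2 in CH2Cl2 oxidises it to 1-[2-hydroxy-4,6-bis(methoxymethoxy)-3-(3-methylbut-2-en-1-yl)phenyl]ethan-1-one F2. Claisen–Schmidt condensation of F2 with aldehyde 16 (KOH, EtOH, rt) gives (E)-1-[2-hydroxy-4,6-bis(methoxymethoxy)-3-(3-methylbut-2-en-1-yl)phenyl]-3-[4-(methoxymethoxy)-3-(3-methylbut-2-en-1-yl)phenyl]prop-2-en-1-one F3, whose chelated phenol is protected (NaH, MOMCl, DMF) to give (E)-3-[4-(methoxymethoxy)-3-(3-methylbut-2-en-1-yl)phenyl]-1-[2,4,6-tris(methoxymethoxy)-3-(3-methylbut-2-en-1-yl)phenyl]prop-2-en-1-one F4. Julia–Colonna epoxidation (poly-L-leucine, urea–H2O2, DBU, THF) gives [(2R,3S)-3-[4-(methoxymethoxy)-3-(3-methylbut-2-en-1-yl)phenyl]oxiran-2-yl][2,4,6-tris(methoxymethoxy)-3-(3-methylbut-2-en-1-yl)phenyl]methanone F5. HCl in MeOH then removes the four MOM groups, and the freed 2'-phenol opens the epoxide at the benzylic carbon with inversion (6-endo) to give the trans-(2R,3R) flavanonol. This returns to the route at the target 21.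

Step 5 (carbene-catalysed hydroxymethylation) is the second risk. The aldehyde 9 is doubly ortho-substituted, very electron-rich and hydrogen-bonded, so formation of the Breslow intermediate may be too slow. The fallback sets out from phenol 6 and bypasses the aldehyde. Its magnesium phenoxide (EtMgBr, toluene/Et2O) reacts with ethyl glyoxylate in an ortho-specific hydroxyalkylation to give ethyl 2-hydroxy-2-[2-hydroxy-4,6-bis(methoxymethoxy)-3-(3-methylbut-2-en-1-yl)phenyl]acetate F6. LiAlH4 (THF, 0 °C) reduces the ester to 1-[2-hydroxy-4,6-bis(methoxymethoxy)-3-(3-methylbut-2-en-1-yl)phenyl]ethane-1,2-diol F7, and MnO2 in CH2Cl2 oxidises only the benzylic hydroxyl. This returns to the route at 10.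

Step 9 (seven-membered acetal formation) is the third risk. The phenol is hindered and chelated, and the equilibrium exchange may stall at the open mixed acetal or give oligomers. The fallback replaces the equilibrium exchange by a kinetically driven silyl acetalisation and sets out from 10. Silylation (TMSCl, imidazole, CH2Cl2) gives 1-[4,6-bis(methoxymethoxy)-3-(3-methylbut-2-en-1-yl)-2-(trimethylsilyloxy)phenyl]-2-(trimethylsilyloxy)ethan-1-one F8, which reacts with aldehyde 16 under catalytic TMSOTf in CH2Cl2 at −78 °C (Noyori acetalisation), driven by siloxane formation. This returns to the route at 18.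

**Further compounds**
F1 | step 10 | racemic 2-(1-hydroxyethyl)-3,5-bis(methoxymethoxy)-6-(3-methylbut-2-en-1-yl)phenol | CC(O)c1c(O)c(CC=C(C)C)c(OCOC)cc1OCOC
F2 | step 10 | 1-[2-hydroxy-4,6-bis(methoxymethoxy)-3-(3-methylbut-2-en-1-yl)phenyl]ethan-1-one | CC(=O)c1c(O)c(CC=C(C)C)c(OCOC)cc1OCOC
F3 | step 10 | (E)-1-[2-hydroxy-4,6-bis(methoxymethoxy)-3-(3-methylbut-2-en-1-yl)phenyl]-3-[4-(methoxymethoxy)-3-(3-methylbut-2-en-1-yl)phenyl]prop-2-en-1-one | O=C(/C=C/c1ccc(OCOC)c(CC=C(C)C)c1)c1c(O)c(CC=C(C)C)c(OCOC)cc1OCOC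
F4 | step 10 | (E)-3-[4-(methoxymethoxy)-3-(3-methylbut-2-en-1-yl)phenyl]-1-[2,4,6-tris(methoxymethoxy)-3-(3-methylbut-2-en-1-yl)phenyl]prop-2-en-1-one | O=C(/C=C/c1ccc(OCOC)c(CC=C(C)C)c1)c1c(OCOC)c(CC=C(C)C)c(OCOC)cc1OCOC
F5 | step 10 | [(2R,3S)-3-[4-(methoxymethoxy)-3-(3-methylbut-2-en-1-yl)phenyl]oxiran-2-yl][2,4,6-tris(methoxymethoxy)-3-(3-methylbut-2-en-1-yl)phenyl]methanone | O=C([C@@H]1O[C@H]1c1ccc(OCOC)c(CC=C(C)C)c1)c1c(OCOC)c(CC=C(C)C)c(OCOC)cc1OCOC
F6 | step 5 | racemic ethyl 2-hydroxy-2-[2-hydroxy-4,6-bis(methoxymethoxy)-3-(3-methylbut-2-en-1-yl)phenyl]acetate | CCOC(=O)C(O)c1c(O)c(CC=C(C)C)c(OCOC)cc1OCOC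
F7 | step 5 | racemic 1-[2-hydroxy-4,6-bis(methoxymethoxy)-3-(3-methylbut-2-en-1-yl)phenyl]ethane-1,2-diol | OCC(O)c1c(O)c(CC=C(C)C)c(OCOC)cc1OCOC
F8 | step 9 | 1-[4,6-bis(methoxymethoxy)-3-(3-methylbut-2-en-1-yl)-2-(trimethylsilyloxy)phenyl]-2-(trimethylsilyloxy)ethan-1-one | C[Si](C)(C)OCC(=O)c1c(O[Si](C)(C)C)c(CC=C(C)C)c(OCOC)cc1OCOC
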